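In this stirred vessel the electrophile runs in over 30 s onto nucleophile and free base, and you want to know how much of it has reacted after 15 min.

the same everywhere: electrophile 0.050 M (fed, over 30 s)

|  | nucleophile | free base | remark | time |
|---|---|---|---|---|
| gamma | 0.060 M | 0.093 M | run made earlier |  |
| eta | 0.060 M | 0.27 M | run made earlier |  |
| dawn | 0.0600 M | 0.0750 M |  | 15 min |
| noon | 0.0600 M | 0.110 M |  | 15 min |
| summer | 0.0600 M | 0.170 M |  | 15 min |

| run | time / min | electrophile / % | product / % |
|---|---|---|---|
| gamma | 1.33 | 29.3 | 71.8 |
| gamma | 2.00 | 26.6 | 74.4 |
| gamma | 3.00 | 25.1 | 76.8 |
| gamma | 5.00 | 23.8 | 76.7 |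
| gamma | 10.0 | 23.4 | 74.9 |
| gamma | 15.0 | 25.1 | 75.9 |
| eta | 1.33 | 20.7 | 78.1 |
| eta | 2.00 | 16.7 | 81.8 |
| eta | 3.00 | 12.9 | 86.5 |
| eta | 5.00 | 12.9 | 88.2 |
| eta | 10.0 | 10.1 | 88.1 |
| eta | 15.0 | 11.7 | 89.6 |

(each reading ± 1 percentage point)

- what was read earlier has a scatter of 1 percentage point, one standard deviation

- part of the electrophile that has reacted at the end, dawn
- part of the electrophile that has reacted at the end, noon
- part of the electrophile that has reacted at the end, summer
- what raising the concentration of free base from its lowest to its highest value here does to the part of the electrophile that has reacted (changes below 5 percentage points count as none) (it rises / no change / it falls)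

Begin with the plateaus. Over its readings from 5.00 min on, the gamma run averages 75.8% product and the eta run 88.6%. Between 5.00 min and 15.0 min gamma goes from 76.7% to 75.9% and eta from 88.2% to 89.6%, changes of about the scatter, so you treat both as end states.

Could a simple equilibrium of electrophile and nucleophile describe them? Product squared over what is left of those two comes to 5.39 in gamma but 22.0 in eta, so that estimate fails. Now let free base be used up one-to-one as well. The plateau quotient, an apparent equilibrium constant, is the square of the product concentration divided by what is left of electrophile, nucleophile and free base. It gives 97.8 M⁻¹ in gamma and 97.6 M⁻¹ in eta, two different flasks, so you carry 97.7 M⁻¹.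

For dawn, start from gamma's 75.8% and use the quotient to find the electrophile left. That gives 64.1% reacted. The objection is that this swings past the answer, so take the mean of guess and result, 70.0%, and go round again. The next result is 75.0%, with mean 72.5%. One more round gives 70.8%, with mean 71.6%, and that is your figure for dawn.

The forecast says 72% for dawn, 78.6% for noon and 84.3% for summer, and for the trend, it rises. Its ground is the same reading of the plateaus: “This looks like an equilibrium rather than slow kinetics”.

The flasks give 74.0% at dawn, 78.2% at noon and 83.2% in summer, so with more free base the part reacted goes as follows: it rises, a change of 9.2 percentage points from dawn to summer, and the forecast holds.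

    electrophile + nucleophile ⇌ acid set free + product (K = 0.510, k = 2.90 M⁻¹ s⁻¹)
    nucleophile + acid set free ⇌ protonated nucleophile, settled at all times (K = 60000 M⁻¹)
    acid set free + free base ⇌ salt of the base, settled at all times (K = 1000 M⁻¹)

At dawn's end, protonated nucleophile 0.0216 M, salt of the base 0.0152 M and acid set free 2.54 × 10⁻⁴ M together match the product, 0.0370 M, one acid per product. Now take 97.7 M⁻¹ to a flask like noon but with 0.20 M of electrophile. Starting as if the whole 0.0600 M of nucleophile had reacted, one round gives 0.0547 M reacted and a second 0.0562 M, which is 28.1% of that charge, and that flask stands at 24.5%.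

(The earlier runs and the new flask are calculated on assumed constants, noise included.)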